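The veratrate carbonyl carbon is treated as a carbonic-acid linchpin. It is first hung on the benzylic oxygen at C1 of an enantiopure anti homoallylic alcohol as an imidazole-1-carboxylate. Its bond to C1′ of the 3,4-dimethoxyphenyl ring is then made with the aryl Grignard reagent. This one operation unites the two aryl-bearing halves and stops at the ester: the 4′-methoxy group para to the new bond makes the product carbonyl a vinylogous carbonate, far less electrophilic than the acyl imidazole. The vinyl group masks C3. Cleavage to the aldehyde and Felkin-controlled methyl addition complete the 1,2-anti, 1,3-anti triad.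

Key step: step 3

Numbering used: C1 is the benzylic carbon bearing the ester oxygen, C2 the methyl-bearing carbon, C3 the free carbinol carbon and C4 the terminal methyl. Primed numbers refer to the 3,4-dimethoxybenzoyl ring.

Assumption: (R)-TRIP is taken to steer the crotyl transfer to the Re face of an aryl aldehyde, as it does in the parent allylboration; were the sense opposite, the (S)-acid would be used.

Step 1
Reactants: 1 3,4,5-trimethoxybenzaldehyde; 2 (E)-crotylboronic acid pinacol ester
Product: 3 (1R,2R)-2-methyl-1-(3,4,5-trimethoxyphenyl)but-3-en-1-ol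
Conditions: (R)-TRIP (5 mol %), toluene, −30 °C; aqueous work-up
Reagents that add atoms: none
Why: In this chiral phosphoric acid-catalysed crotylboration the closed Zimmerman–Traxler chair should turn the E geometry of 2 into the C1–O/C2–Me anti relationship, while the catalyst, hydrogen-bonded to the pseudo-axial boronate oxygen and the formyl hydrogen, should open the Re face of 1 and so set 1R,2R.

Step 2
Reactants: 3 (1R,2R)-2-methyl-1-(3,4,5-trimethoxyphenyl)but-3-en-1-ol; 4 1,1′-carbonyldiimidazole
Product: 5 (1R,2R)-2-methyl-1-(3,4,5-trimethoxyphenyl)but-3-en-1-yl 1H-imidazole-1-carboxylate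
Conditions: CH2Cl2, rt; water wash; stored cold and used soon
Reagents that add atoms: none
Why: O-acylation of a secondary alcohol with CDI (imidazole carbamate formation) should stop after one substitution because 5 is much less electrophilic than 4, and the C1–O bond is not touched, so both stereocentres are kept.

Step 3
Reactants: 5 (1R,2R)-2-methyl-1-(3,4,5-trimethoxyphenyl)but-3-en-1-yl 1H-imidazole-1-carboxylate; 6 4-bromo-1,2-dimethoxybenzene
Product: 8 (1R,2R)-2-methyl-1-(3,4,5-trimethoxyphenyl)but-3-en-1-yl 3,4-dimethoxybenzoate, via 3,4-dimethoxyphenylmagnesium bromide 7 (not isolated)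
Conditions: 6, Mg, THF, 40 °C; then 5 (7 in slight excess), THF, −20 to 0 °C; aqueous work-up
Reagents that add atoms: none
Why: The carbanionic C1′ of 7, para to the 4′-methoxy group, adds to the carbamate carbonyl of 5, whose imidazole N3 can bind magnesium, and the tetrahedral adduct collapses with loss of imidazolide to leave the aryl–C(=O) bond. This is the known ester synthesis from Grignard reagents and alkyl imidazole-1-carboxylates, an acyl substitution at the carbonic acid level. No ring is closed and no stereocentre is formed; C1 and C2 are only carried through, because the benzylic C–O bond is never broken. The step needs mono-addition, which the substrate secures: the product carbonyl is conjugated with the 4′-methoxy group and flanked by a branched benzylic alkoxy group, so it should be far less electrophilic than the acyl imidazole. If the adduct expelled the alkoxide instead, the aroyl imidazole and magnesium alkoxide so formed should recombine to the same ester. The vinyl group is inert to 7.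

Step 4
Reactants: 8 (1R,2R)-2-methyl-1-(3,4,5-trimethoxyphenyl)but-3-en-1-yl 3,4-dimethoxybenzoate
Product: 9 (1R,2S)-2-methyl-3-oxo-1-(3,4,5-trimethoxyphenyl)propyl 3,4-dimethoxybenzoate
Conditions: OsO4 (2 mol %), NaIO4, 2,6-lutidine, dioxane/H2O, rt; used crude
Reagents that add atoms: sodium periodate, [Na+].[O-]I(=O)(=O)=O
Why: The Lemieux–Johnson cleavage (catalytic dihydroxylation, then periodate glycol fission) should attack only the terminal alkene and spare the ester and both electron-rich rings, and the lutidine buffer should keep the β-aroyloxy aldehyde from epimerising at C2 or eliminating.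

Step 5
Reactants: 9 (1R,2S)-2-methyl-3-oxo-1-(3,4,5-trimethoxyphenyl)propyl 3,4-dimethoxybenzoate
Product: 10 (1R,2R,3S)-3-hydroxy-2-methyl-1-(3,4,5-trimethoxyphenyl)butyl 3,4-dimethoxybenzoate
Conditions: MeTi(OiPr)3, CH2Cl2/THF, −78 to −30 °C; aqueous work-up
Reagents that add atoms: methyltitanium triisopropoxide, C[Ti](OC(C)C)(OC(C)C)OC(C)C
Why: Carbonyl addition of this non-basic, aldehyde-selective and non-chelating methyltitanium reagent should follow Felkin–Anh control, with methyl attacking anti to the large C1 substituent to give C2–Me/C3–OH syn (3S); the polar 1,3-anti preference of the β-aroyloxy group reinforces this because C2–Me and C1–O are anti, and the ester is left alone.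

Compound list
1 | 3,4,5-trimethoxybenzaldehyde | COc1cc(C=O)cc(OC)c1OC | starting material
2 | (E)-crotylboronic acid pinacol ester | C/C=C/CB1OC(C)(C)C(C)(C)O1 | starting material
3 | (1R,2R)-2-methyl-1-(3,4,5-trimethoxyphenyl)but-3-en-1-ol | O[C@@H](c1cc(OC)c(OC)c(OC)c1)[C@H](C)C=C | intermediate
4 | 1,1′-carbonyldiimidazole | O=C(n1ccnc1)n1ccnc1 | starting material
5 | (1R,2R)-2-methyl-1-(3,4,5-trimethoxyphenyl)but-3-en-1-yl 1H-imidazole-1-carboxylate | O=C(O[C@@H](c1cc(OC)c(OC)c(OC)c1)[C@H](C)C=C)n1ccnc1 | intermediate
6 | 4-bromo-1,2-dimethoxybenzene | COc1ccc(Br)cc1OC | starting material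
7 | 3,4-dimethoxyphenylmagnesium bromide (not isolated) | COc1ccc([Mg]Br)cc1OC | intermediate
8 | (1R,2R)-2-methyl-1-(3,4,5-trimethoxyphenyl)but-3-en-1-yl 3,4-dimethoxybenzoate | COc1ccc(C(=O)O[C@@H](c2cc(OC)c(OC)c(OC)c2)[C@H](C)C=C)cc1OC | intermediate
9 | (1R,2S)-2-methyl-3-oxo-1-(3,4,5-trimethoxyphenyl)propyl 3,4-dimethoxybenzoate | COc1ccc(C(=O)O[C@@H](c2cc(OC)c(OC)c(OC)c2)[C@H](C)C=O)cc1OC | intermediate
10 | (1R,2R,3S)-3-hydroxy-2-methyl-1-(3,4,5-trimethoxyphenyl)butyl 3,4-dimethoxybenzoate | COc1ccc(C(=O)O[C@@H](c2cc(OC)c(OC)c(OC)c2)[C@H](C)[C@H](C)O)cc1OC | target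

Total step count: 5. Longest linear sequence: 5 steps (1 → 3 → 5 → 8 → 9 → 10).

Steps most likely to fail

First, step 5. The methyl addition may show too little facial selectivity, or the aroyl group may migrate to the newly formed C3 alkoxide. The fallback sets C3 before the ester is built, by internal hydride delivery, and sets out from 3.
- Tsuji–Wacker oxidation (PdCl2, CuCl, O2, DMF/H2O) should give the ketol (3S,4R)-4-hydroxy-3-methyl-4-(3,4,5-trimethoxyphenyl)butan-2-one F1.
- Evans–Saksena reduction (Me4NBH(OAc)3, MeCN/AcOH, −30 °C) should give the 1,3-anti diol (1R,2R,3S)-2-methyl-1-(3,4,5-trimethoxyphenyl)butane-1,3-diol F2.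
- Silylation of the less hindered C3 hydroxyl (TESCl, imidazole, CH2Cl2, −20 °C) should give (1R,2S,3S)-2-methyl-3-(triethylsilyloxy)-1-(3,4,5-trimethoxyphenyl)butan-1-ol F3.
- Treatment with 4 should give (1R,2S,3S)-2-methyl-3-(triethylsilyloxy)-1-(3,4,5-trimethoxyphenyl)butyl 1H-imidazole-1-carboxylate F4.
- Addition of 7 under the conditions of step 3 should give (1R,2S,3S)-2-methyl-3-(triethylsilyloxy)-1-(3,4,5-trimethoxyphenyl)butyl 3,4-dimethoxybenzoate F5.
- AcOH/THF/H2O then frees the C3 hydroxyl, and the line comes back to the route at 10.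

Second, step 4. The aroyloxy group may be lost by β-elimination, or C2 may epimerise, while the aldehyde is formed and handled. The fallback avoids the aldehyde and sets out from 8. Tsuji–Wacker oxidation (PdCl2, CuCl, O2, DMF/H2O) should give the methyl ketone (1R,2S)-2-methyl-3-oxo-1-(3,4,5-trimethoxyphenyl)butyl 3,4-dimethoxybenzoate F6. A reagent-controlled CBS reduction with (R)-Me-CBS and BH3·SMe2 (toluene, −20 °C), which differentiates methyl from the branched chain, should then deliver the 3S alcohol. The line comes back to the route at 10.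

Third, step 3. A second addition of the Grignard reagent to the ester, or decarboxylative decay of the benzylic imidazole carbamate before it reacts, may erode the coupling. The fallback makes the same aryl–carbonyl bond by transition-metal catalysis and sets out from 3. Palladium-catalysed alkoxycarbonylation of commercial 4-iodo-1,2-dimethoxybenzene under CO (1 atm) uses Pd(OAc)2, Xantphos and Et3N in toluene at 80 °C. CO inserts into the aryl–palladium bond and alcohol 3 captures the acyl palladium species. The line comes back to the route at 8 and makes no new compound on the way.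

Further compounds
F1 | step 5 | (3S,4R)-4-hydroxy-3-methyl-4-(3,4,5-trimethoxyphenyl)butan-2-one | O[C@@H](c1cc(OC)c(OC)c(OC)c1)[C@H](C)C(C)=O
F2 | step 5 | (1R,2R,3S)-2-methyl-1-(3,4,5-trimethoxyphenyl)butane-1,3-diol | O[C@@H](c1cc(OC)c(OC)c(OC)c1)[C@H](C)[C@H](C)O
F3 | step 5 | (1R,2S,3S)-2-methyl-3-(triethylsilyloxy)-1-(3,4,5-trimethoxyphenyl)butan-1-ol | O[C@@H](c1cc(OC)c(OC)c(OC)c1)[C@H](C)[C@H](C)O[Si](CC)(CC)CC
F4 | step 5 | (1R,2S,3S)-2-methyl-3-(triethylsilyloxy)-1-(3,4,5-trimethoxyphenyl)butyl 1H-imidazole-1-carboxylate | O=C(O[C@@H](c1cc(OC)c(OC)c(OC)c1)[C@H](C)[C@H](C)O[Si](CC)(CC)CC)n1ccnc1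
F5 | step 5 | (1R,2S,3S)-2-methyl-3-(triethylsilyloxy)-1-(3,4,5-trimethoxyphenyl)butyl 3,4-dimethoxybenzoate | COc1ccc(C(=O)O[C@@H](c2cc(OC)c(OC)c(OC)c2)[C@H](C)[C@H](C)O[Si](CC)(CC)CC)cc1OC
F6 | step 4 | (1R,2S)-2-methyl-3-oxo-1-(3,4,5-trimethoxyphenyl)butyl 3,4-dimethoxybenzoate | COc1ccc(C(=O)O[C@@H](c2cc(OC)c(OC)c(OC)c2)[C@H](C)C(C)=O)cc1OC
F0 | step 3 | none | none
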